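The two halves are the same lactone acid in mirror-image form, so one racemic monomer synthesis serves both. The cyclohexane ring is cut by a Diels–Alder disconnection: a 2-isopropyl diene carrying a masked formyl group and acetoxymaleic anhydride join at the ring CH2–C(OH)(CH2OH) bond and at the bond between the lactone α-CH and the allylic ring-fusion CH. The step exploits the cis 1,2-relation of the lactone carbonyl and the CH2OH branch on the cyclohexane ring (anhydride), the tertiary C–O (enol acetate) and an epimerisable ring-fusion centre. Hydrogenation, equilibration, ring-closing metathesis to the oxepinone ring and a chiral ester that separates the antipodes complete the plan.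

Key step: step 4

Remark 1 (locants used below): C1 = lactone α-CH, C2 = lactone C=O, C3 = OCH2, C4 = C(CO2H)=, C5 = =CH, C6 = allylic ring-fusion CH, C7 = CH(iPr), C8 and C9 = ring CH2, C10 = C(OH), C14 = CH2OH; primed locants for the alcohol half.

Remark 2 (reading of the target): all four ring stereocentres of the alcohol half are the mirror image of those of the acid half. Racemic compounds 7–17 are written with the SMILES of the enantiomer that ends in the acid half (series A: with C7→C8→C9→C10→C1→C6 clockwise, isopropyl, C14 and C2 point up and O–C10 down); series B is its mirror image.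

Step 1
Reactants: 1 3-methylbutanal; 2 2,2-dimethoxyacetaldehyde (60 % aqueous solution)
Product: 3 (2E)-4,4-dimethoxy-2-(propan-2-yl)but-2-enal
Conditions: pyrrolidine (10 mol %), PhCO2H (10 mol %), toluene, 50 °C, slow addition of 1
Reagents that add atoms: none
Why: Amine-catalysed crossed aldol condensation (enamine of enolisable 1 adds to non-enolisable 2, then dehydration) should give the thermodynamically preferred E enal, with CHO trans to CH(OMe)2.

Step 2
Reactants: 3 (2E)-4,4-dimethoxy-2-(propan-2-yl)but-2-enal
Product: 4 (3E)-5,5-dimethoxy-3-(propan-2-yl)penta-1,3-diene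
Conditions: Ph3PCH3Br, KOtBu, THF, 0 °C
Reagents that add atoms: methyltriphenylphosphonium bromide, C[P+](c1ccccc1)(c1ccccc1)c1ccccc1.[Br-]
Why: Wittig methylenation of the enal carbonyl leaves the trisubstituted E double bond untouched, so the acetal carbon stays trans to the new vinyl group.

Step 3
Reactants: 5 di-O-acetyl-L-tartaric anhydride
Product: 6 acetoxymaleic anhydride
Conditions: Et3N (1.0 equiv), CH2Cl2, 0 °C; distillation under reduced pressure
Reagents that add atoms: none
Why: E1cB elimination of acetic acid from the β-acetoxy anhydride should give the enol acetate, with loss of both stereocentres of 5.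

Step 4
Reactants: 4 (3E)-5,5-dimethoxy-3-(propan-2-yl)penta-1,3-diene; 6 acetoxymaleic anhydride
Product: 7 rac-3a-acetoxy-7-(dimethoxymethyl)-6-(propan-2-yl)-3a,4,7,7a-tetrahydro-2-benzofuran-1,3-dione (endo adduct; CH(OMe)2 cis to the anhydride ring; OAc on the other face)
Conditions: toluene, BHT (cat.), 90 °C, sealed tube, no base
Reagents that add atoms: none
Why: Thermal normal-demand Diels–Alder reaction: the HOMO of diene 4 and the LUMO of anhydride 6 combine in a concerted, asynchronous, suprafacial [4+2] cycloaddition that forms C9–C10 and C1–C6 at once. The closest known reaction type is the cycloaddition of citraconic or acetoxymaleic anhydride with 2-alkyl-1,3-dienes. It closes the six-membered carbocycle (C1, C6–C10) by intermolecular [4+2] ring formation, while the anhydride ring is carried in unchanged. C1 and C10 arise cis from the Z alkene locked in the five-membered anhydride, which fixes C2 and C14 cis and O–C10 trans to them; C6 follows the endo rule but its configuration is reset by equilibration in step 8, and the adduct is racemic, as wanted. The step needs regioselectivity: the isopropyl group on C7 makes C6 the more nucleophilic terminus, which should bond to the unsubstituted dienophile carbon C1 and leave the unhindered CH2 terminus C9 to the acetoxy-bearing C10 (para relation of isopropyl and acetoxy), and the steric clash of a C6–C10 pairing reinforces this. Amine bases are kept out so that the β-acetoxy anhydride does not eliminate acetic acid.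

Step 5
Reactants: 7 rac-cyclohexene anhydride (endo adduct)
Product: 8 rac-3a-acetoxy-7-(dimethoxymethyl)-6-(propan-2-yl)hexahydro-2-benzofuran-1,3-dione (isopropyl, CH(OMe)2 and anhydride ring all cis; OAc trans)
Conditions: H2 (3 atm), PtO2 (5 mol %), EtOAc, rt
Reagents that add atoms: none
Why: Heterogeneous syn hydrogenation of the C7=C8 bond from the convex face of the cis-fused bicycle, anti to the anhydride ring and the pseudo-axial CH(OMe)2 group, should set C7 with isopropyl cis to C2 and C14 and trans to the acetoxy group.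

Step 6
Reactants: 8 rac-saturated acetoxy anhydride
Product: 11 rac-7-(dimethoxymethyl)-3a-hydroxy-6-(propan-2-yl)hexahydro-2-benzofuran-1(3H)-one (cis-fused γ-lactone), via sodium carboxylate 9 (not isolated), via potassium carboxylate 10 (not isolated)
Conditions: NaBH4, THF, −20 → 0 °C; then KOH, MeOH/H2O, 40 °C; then AcOH to pH 5, concentration from toluene; chromatography
Reagents that add atoms: none
Why: Hydride reduction of the cyclic anhydride should occur at the more electrophilic carbonyl next to the acetoxy-bearing quaternary carbon (the usual regiochemistry for unsymmetrical succinic anhydrides) and give the C14 alcohol; saponification then removes the acetate while no lactone is present (no β-elimination), and the cis hydroxy acid closes to the neutral, chromatographable γ-lactone on mild acidification without touching a stereocentre.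

Step 7
Reactants: 11 rac-hydroxy γ-lactone
Product: 14 rac-2-{[(tert-butyldiphenylsilyl)oxy]methyl}-6-(dimethoxymethyl)-2-hydroxy-5-(propan-2-yl)cyclohexane-1-carboxylic acid (CO2H, CH2OSi, isopropyl and CH(OMe)2 cis; OH trans), via lithium carboxylate 12 (not isolated), via bis-silyl compound 13 (not isolated)
Conditions: LiOH·H2O (1.05 equiv), THF/H2O, rt; evaporation from toluene; TBDPSCl (3 equiv), imidazole, DMF, rt; then K2CO3, MeOH/THF/H2O, rt; pH 5 work-up
Reagents that add atoms: lithium hydroxide, [Li+].[OH-]; tert-butyl(chloro)diphenylsilane, CC(C)(C)[Si](Cl)(c1ccccc1)c1ccccc1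
Why: Saponification of the purified lactone with one equivalent of LiOH, silylation of the primary alcohol and the carboxylate (the tertiary alcohol is too hindered) and selective solvolysis of the labile silyl ester is the standard way to hold a γ-hydroxy acid open; it leaves O–C14 protected and the C2 acid free.

Step 8
Reactants: 14 rac-silyloxy acid acetal
Product: 16 rac-2-{[(tert-butyldiphenylsilyl)oxy]methyl}-6-formyl-2-hydroxy-5-(propan-2-yl)cyclohexane-1-carboxylic acid (CHO trans to CO2H and to isopropyl), via cis aldehyde 15 (not isolated)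
Conditions: PPTS (cat.), acetone/H2O, 40 °C; then K2CO3, MeOH, rt; pH 5 work-up
Reagents that add atoms: water, O
Why: Mild acetal hydrolysis followed by base-mediated enolisation of the aldehyde should epimerise C6 to the all-equatorial arrangement (relief of the 1,3-diaxial CHO/CH2OSi clash), a thermodynamic funnel that sets C6 independently of its configuration in 15.

Step 9
Reactants: 16 rac-trans aldehyde acid
Product: 17 rac-2-{[(tert-butyldiphenylsilyl)oxy]methyl}-6-ethenyl-2-hydroxy-5-(propan-2-yl)cyclohexane-1-carboxylic acid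
Conditions: Ph3PCH3Br (3.5 equiv), KOtBu (3.4 equiv), THF, 0 °C → rt
Reagents that add atoms: methyltriphenylphosphonium bromide, C[P+](c1ccccc1)(c1ccccc1)c1ccccc1.[Br-]
Why: Wittig methylenation of the aldehyde tolerates the carboxylate and the tertiary alkoxide, and C6 is already in its thermodynamic configuration, so the basic ylide cannot erode it.

Step 10
Reactants: 18 2-(bromomethyl)prop-2-enoic acid; 19 (1S)-1-(4-methoxyphenyl)ethanol
Product: 20 (1S)-1-(4-methoxyphenyl)ethyl 2-(bromomethyl)prop-2-enoate
Conditions: DCC, DMAP (5 mol %), CH2Cl2, −10 °C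
Reagents that add atoms: none
Why: Steglich esterification acylates the O–H bond of 19, so the S stereocentre is retained in a chiral ester that can later be cleaved oxidatively.

Step 11
Reactants: 17 rac-vinyl acid; 20 (1S)-1-(4-methoxyphenyl)ethyl 2-(bromomethyl)prop-2-enoate
Product: 21 series A ester of 17 with the 2-{[(1S)-1-(4-methoxyphenyl)ethoxy]carbonyl}prop-2-en-1-yl group and 22 its series B diastereomer (1:1 mixture expected)
Conditions: K2CO3, DMF, 0 °C → rt
Reagents that add atoms: none
Why: O-Alkylation of the carboxylate by the allylic bromide (SN2 and SN2′ give the same ester) joins racemic 17 to the S ester and gives two diastereomers that differ only in the sense of the ring stereocentres.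

Step 12
Reactants: 21 series A diene ester; 22 series B diene ester
Product: 23 series A (1S)-1-(4-methoxyphenyl)ethyl 9-{[(tert-butyldiphenylsilyl)oxy]methyl}-9-hydroxy-1-oxo-6-(propan-2-yl)-1,3,5a,6,7,8,9,9a-octahydro-2-benzoxepine-4-carboxylate and 24 its series B diastereomer (separated)
Conditions: second-generation Grubbs catalyst (10 mol %), toluene (2 mM), 80 °C; chromatography
Reagents that add atoms: none
Why: Ring-closing metathesis between the C6 vinyl group and the 1,1-disubstituted acrylate should close the seven-membered lactone across the trans-diequatorial C1/C6 substituents and create the C4=C5 bond (necessarily cis in the ring); the rigid lactone diastereomers should be separable, their series to be assigned by X-ray analysis.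

Step 13
Reactants: 23 series A lactone ester
Product: 25 series A 9-{[(tert-butyldiphenylsilyl)oxy]methyl}-9-hydroxy-1-oxo-6-(propan-2-yl)-1,3,5a,6,7,8,9,9a-octahydro-2-benzoxepine-4-carboxylic acid
Conditions: DDQ, CH2Cl2/pH 7 buffer, rt
Reagents that add atoms: none
Why: Oxidative cleavage of the electron-rich secondary benzylic ester (hydride abstraction, hydrolysis of the cation) should free the C4 acid under neutral conditions that spare the silyl ether and the lactone.

Step 14
Reactants: 24 series B lactone ester
Product: 26 series B (1S)-1-(4-methoxyphenyl)ethyl 9-hydroxy-9-(hydroxymethyl)-1-oxo-6-(propan-2-yl)-1,3,5a,6,7,8,9,9a-octahydro-2-benzoxepine-4-carboxylate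
Conditions: HF·pyridine, pyridine, THF, 0 °C; used at once
Reagents that add atoms: none
Why: Buffered fluoride desilylation frees the primary C14′ alcohol without base, so the alcohol should not attack the neighbouring lactone carbonyl.

Step 15
Reactants: 25 series A acid; 26 series B alcohol
Product: 27 heterochiral diester (C4 carboxyl of the A half on O–C14′ of the B half; silyl ether on the A half; chiral ester on the B half)
Conditions: MNBA (2-methyl-6-nitrobenzoic anhydride), DMAP, Et3N, CH2Cl2, rt
Reagents that add atoms: none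
Why: Mixed-anhydride esterification should acylate the only primary alcohol, the tertiary alcohols of both halves being too hindered to compete.

Step 16
Reactants: 27 protected heterochiral diester
Product: 28 silyl-protected dimer acid
Conditions: DDQ, CH2Cl2/pH 7 buffer, rt
Reagents that add atoms: none
Why: The same oxidative cleavage of the 1-(4-methoxyphenyl)ethyl ester frees the C4′ acid while O–C14 is still silylated, so no free primary alcohol is exposed.

Step 17
Reactants: 28 silyl-protected dimer acid
Product: 29 CNP0340505.1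
Conditions: HF·pyridine, pyridine, THF, 0 °C → rt
Reagents that add atoms: none
Why: Buffered fluoride cleavage of the primary silyl ether as the last step frees C14–OH under mild, non-basic conditions and leaves all esters in place.

Compound list
1 | 3-methylbutanal | CC(C)CC=O | starting material
2 | 2,2-dimethoxyacetaldehyde | COC(OC)C=O | starting material
3 | (2E)-4,4-dimethoxy-2-(propan-2-yl)but-2-enal | O=C/C(=C/C(OC)OC)C(C)C | intermediate
4 | (3E)-5,5-dimethoxy-3-(propan-2-yl)penta-1,3-diene | C=C/C(=C/C(OC)OC)C(C)C | intermediate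
5 | (3R,4R)-2,5-dioxooxolane-3,4-diyl diacetate (di-O-acetyl-L-tartaric anhydride) | O=C1OC(=O)[C@H](OC(C)=O)[C@H]1OC(C)=O | starting material
6 | 2,5-dioxo-2,5-dihydrofuran-3-yl acetate (acetoxymaleic anhydride) | CC(=O)OC1=CC(=O)OC1=O | intermediate
7 | rac-3a-acetoxy-7-(dimethoxymethyl)-6-(propan-2-yl)-3a,4,7,7a-tetrahydro-2-benzofuran-1,3-dione, endo adduct | CC(C)C1=CC[C@@]2(OC(C)=O)C(=O)OC(=O)[C@H]2[C@H]1C(OC)OC | intermediate
8 | rac-3a-acetoxy-7-(dimethoxymethyl)-6-(propan-2-yl)hexahydro-2-benzofuran-1,3-dione | CC(C)[C@H]1CC[C@@]2(OC(C)=O)C(=O)OC(=O)[C@H]2[C@H]1C(OC)OC | intermediate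
9 | sodium rac-2-acetoxy-6-(dimethoxymethyl)-2-(hydroxymethyl)-5-(propan-2-yl)cyclohexane-1-carboxylate | CC(C)[C@H]1CC[C@@](OC(C)=O)(CO)[C@@H](C(=O)[O-])[C@H]1C(OC)OC.[Na+] | intermediate
10 | potassium rac-6-(dimethoxymethyl)-2-hydroxy-2-(hydroxymethyl)-5-(propan-2-yl)cyclohexane-1-carboxylate | CC(C)[C@H]1CC[C@@](O)(CO)[C@@H](C(=O)[O-])[C@H]1C(OC)OC.[K+] | intermediate
11 | rac-7-(dimethoxymethyl)-3a-hydroxy-6-(propan-2-yl)hexahydro-2-benzofuran-1(3H)-one | CC(C)[C@H]1CC[C@@]2(O)COC(=O)[C@H]2[C@H]1C(OC)OC | intermediate
12 | lithium rac-6-(dimethoxymethyl)-2-hydroxy-2-(hydroxymethyl)-5-(propan-2-yl)cyclohexane-1-carboxylate | CC(C)[C@H]1CC[C@@](O)(CO)[C@@H](C(=O)[O-])[C@H]1C(OC)OC.[Li+] | intermediate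
13 | rac-tert-butyldiphenylsilyl ester of acid 14 | CC(C)[C@H]1CC[C@@](O)(CO[Si](c2ccccc2)(c2ccccc2)C(C)(C)C)[C@@H](C(=O)O[Si](c2ccccc2)(c2ccccc2)C(C)(C)C)[C@H]1C(OC)OC | intermediate
14 | rac-2-{[(tert-butyldiphenylsilyl)oxy]methyl}-6-(dimethoxymethyl)-2-hydroxy-5-(propan-2-yl)cyclohexane-1-carboxylic acid | CC(C)[C@H]1CC[C@@](O)(CO[Si](c2ccccc2)(c2ccccc2)C(C)(C)C)[C@@H](C(=O)O)[C@H]1C(OC)OC | intermediate
15 | rac-6-formyl analogue of 14, CHO cis to CO2H | CC(C)[C@H]1CC[C@@](O)(CO[Si](c2ccccc2)(c2ccccc2)C(C)(C)C)[C@@H](C(=O)O)[C@H]1C=O | intermediate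
16 | rac-6-formyl analogue of 14, CHO trans to CO2H | CC(C)[C@H]1CC[C@@](O)(CO[Si](c2ccccc2)(c2ccccc2)C(C)(C)C)[C@@H](C(=O)O)[C@@H]1C=O | intermediate
17 | rac-2-{[(tert-butyldiphenylsilyl)oxy]methyl}-6-ethenyl-2-hydroxy-5-(propan-2-yl)cyclohexane-1-carboxylic acid | CC(C)[C@H]1CC[C@@](O)(CO[Si](c2ccccc2)(c2ccccc2)C(C)(C)C)[C@@H](C(=O)O)[C@@H]1C=C | intermediate
18 | 2-(bromomethyl)prop-2-enoic acid | C=C(CBr)C(=O)O | starting material
19 | (1S)-1-(4-methoxyphenyl)ethanol | C[C@H](O)c1ccc(OC)cc1 | starting material
20 | (1S)-1-(4-methoxyphenyl)ethyl 2-(bromomethyl)prop-2-enoate | C=C(CBr)C(=O)O[C@@H](C)c1ccc(OC)cc1 | intermediate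
21 | series A diene ester | CC(C)[C@H]1CC[C@@](O)(CO[Si](c2ccccc2)(c2ccccc2)C(C)(C)C)[C@@H](C(=O)OCC(=C)C(=O)O[C@@H](C)c2ccc(OC)cc2)[C@@H]1C=C | intermediate
22 | series B diene ester | CC(C)[C@@H]1CC[C@](O)(CO[Si](c2ccccc2)(c2ccccc2)C(C)(C)C)[C@H](C(=O)OCC(=C)C(=O)O[C@@H](C)c2ccc(OC)cc2)[C@H]1C=C | intermediate
23 | series A silyl-protected lactone (1S)-1-(4-methoxyphenyl)ethyl ester | CC(C)[C@H]1CC[C@@](O)(CO[Si](c3ccccc3)(c3ccccc3)C(C)(C)C)[C@H]2C(=O)OCC(C(=O)O[C@@H](C)c3ccc(OC)cc3)=C[C@H]12 | intermediate
24 | series B silyl-protected lactone (1S)-1-(4-methoxyphenyl)ethyl ester | CC(C)[C@@H]1CC[C@](O)(CO[Si](c3ccccc3)(c3ccccc3)C(C)(C)C)[C@@H]2C(=O)OCC(C(=O)O[C@@H](C)c3ccc(OC)cc3)=C[C@@H]12 | intermediate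
25 | series A silyl-protected lactone acid | CC(C)[C@H]1CC[C@@](O)(CO[Si](c3ccccc3)(c3ccccc3)C(C)(C)C)[C@H]2C(=O)OCC(C(=O)O)=C[C@H]12 | intermediate
26 | series B diol lactone (1S)-1-(4-methoxyphenyl)ethyl ester | CC(C)[C@@H]1CC[C@](O)(CO)[C@@H]2C(=O)OCC(C(=O)O[C@@H](C)c3ccc(OC)cc3)=C[C@@H]12 | intermediate
27 | protected heterochiral diester | CC(C)[C@H]1CC[C@@](O)(CO[Si](c5ccccc5)(c5ccccc5)C(C)(C)C)[C@H]2C(=O)OCC(C(=O)OC[C@@]3(O)CC[C@@H](C(C)C)[C@@H]4C=C(C(=O)O[C@@H](C)c5ccc(OC)cc5)COC(=O)[C@H]43)=C[C@H]12 | intermediate
28 | silyl-protected dimer acid | CC(C)[C@H]1CC[C@@](O)(CO[Si](c5ccccc5)(c5ccccc5)C(C)(C)C)[C@H]2C(=O)OCC(C(=O)OC[C@@]3(O)CC[C@@H](C(C)C)[C@@H]4C=C(C(=O)O)COC(=O)[C@H]43)=C[C@H]12 | intermediate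
29 | CNP0340505.1 | CC(C)[C@H]1CC[C@@](O)(CO)[C@H]2C(=O)OCC(C(=O)OC[C@@]3(O)CC[C@@H](C(C)C)[C@@H]4C=C(C(=O)O)COC(=O)[C@H]43)=C[C@H]12 | target

Total step count: 17. Longest linear sequence: 14 steps (1, 2, 4–9, 11, 12, 13, 15, 16, 17).

Steps most likely to fail

Step 4. The diene termini may pair the other way round (C9 with C1, C6 with C10), or the hindered partners may react so slowly that the diene polymerises. The fallback sets out from diene 4 and comes back at lactone 11. It keeps the same two-bond ring construction but moves the introduction of the C10 oxygen behind it. Cycloaddition of 4 with maleic anhydride (symmetrical, so no regiochemical question) gives the anhydride adduct F1. Methanolysis at the carbonyl remote from the C6 branch gives the half ester F2. Its dianion (LiN(iPr)2, 2.2 equiv) is hydroxylated at C10 with 2-(phenylsulfonyl)-3-phenyloxaziridine anti to the neighbouring carboxylate, giving the hydroxy ester F3. LiBH4 reduces the ester but not the carboxylate, and acidification closes the unsaturated hydroxy lactone F4. Hydrogenation (H2, PtO2) as in step 5 then gives 11.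

Step 12. The metathesis may stall at the hindered 1,1-disubstituted acrylate or turn intermolecular, and the two lactone diastereomers may fail to separate. The fallback sets out from aldehyde acid 16 and comes back at lactones 23 and 24. Wittig olefination of 16 with the stabilised phosphorane F5 (made from the corresponding α-bromo ester and PPh3) should give the E seco acids, series A silyl ether F6 and series B silyl ether F7. AcOH/THF/H2O removes only the triethylsilyl group and gives the series A hydroxy acid F8 and the series B hydroxy acid F9, which offer a second point of separation. MNBA/DMAP lactonisation at high dilution then closes the seven-membered ring to 23 and 24.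

Step 15. Under the basic acylation conditions the free primary alcohol of 26 may attack its own lactone carbonyl (translactonisation to the γ-lactone) faster than it is acylated. The fallback sets out from alcohol 26 (with acid 25) and comes back at diester 27. Mitsunobu cyclodehydration of the 1,2-diol (PPh3, DIAD, toluene, neutral) gives the spiro-epoxide F10, which has no free primary hydroxyl. Acid 25 then opens the epoxide at its CH2 terminus (Bu4NBr cat., toluene, 70 °C), forming the ester bond and regenerating the tertiary alcohol with C10′ untouched.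

Further compounds
F1 | step 4 | rac-7-(dimethoxymethyl)-6-(propan-2-yl)-3a,4,7,7a-tetrahydro-2-benzofuran-1,3-dione (endo) | CC(C)C1=CC[C@H]2C(=O)OC(=O)[C@H]2[C@H]1C(OC)OC
F2 | step 4 | rac-2-(dimethoxymethyl)-6-(methoxycarbonyl)-3-(propan-2-yl)cyclohex-3-ene-1-carboxylic acid (all cis) | CC(C)C1=CC[C@@H](C(=O)OC)[C@@H](C(=O)O)[C@H]1C(OC)OC
F3 | step 4 | rac-2-(dimethoxymethyl)-6-hydroxy-6-(methoxycarbonyl)-3-(propan-2-yl)cyclohex-3-ene-1-carboxylic acid (OH trans to CO2H) | CC(C)C1=CC[C@@](O)(C(=O)OC)[C@@H](C(=O)O)[C@H]1C(OC)OC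
F4 | step 4 | rac-7-(dimethoxymethyl)-3a-hydroxy-6-(propan-2-yl)-3a,4,7,7a-tetrahydro-2-benzofuran-1(3H)-one | CC(C)C1=CC[C@@]2(O)COC(=O)[C@H]2[C@H]1C(OC)OC
F5 | step 12 | (1S)-1-(4-methoxyphenyl)ethyl 3-[(triethylsilyl)oxy]-2-(triphenyl-λ5-phosphanylidene)propanoate | CC[Si](CC)(CC)OCC(=P(c1ccccc1)(c1ccccc1)c1ccccc1)C(=O)O[C@@H](C)c1ccc(OC)cc1
F6 | step 12 | series A E seco acid, triethylsilyl ether | CC(C)[C@H]1CC[C@@](O)(CO[Si](c2ccccc2)(c2ccccc2)C(C)(C)C)[C@@H](C(=O)O)[C@@H]1/C=C(\CO[Si](CC)(CC)CC)C(=O)O[C@@H](C)c1ccc(OC)cc1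
F7 | step 12 | series B E seco acid, triethylsilyl ether | CC(C)[C@@H]1CC[C@](O)(CO[Si](c2ccccc2)(c2ccccc2)C(C)(C)C)[C@H](C(=O)O)[C@H]1/C=C(\CO[Si](CC)(CC)CC)C(=O)O[C@@H](C)c1ccc(OC)cc1
F8 | step 12 | series A E seco hydroxy acid | CC(C)[C@H]1CC[C@@](O)(CO[Si](c2ccccc2)(c2ccccc2)C(C)(C)C)[C@@H](C(=O)O)[C@@H]1/C=C(\CO)C(=O)O[C@@H](C)c1ccc(OC)cc1
F9 | step 12 | series B E seco hydroxy acid | CC(C)[C@@H]1CC[C@](O)(CO[Si](c2ccccc2)(c2ccccc2)C(C)(C)C)[C@H](C(=O)O)[C@H]1/C=C(\CO)C(=O)O[C@@H](C)c1ccc(OC)cc1
F10 | step 15 | series B spiro-epoxide (C10′–C14′ oxirane) of lactone ester 26 | CC(C)[C@@H]1CC[C@]3(CO3)[C@@H]2C(=O)OCC(C(=O)O[C@@H](C)c4ccc(OC)cc4)=C[C@@H]12
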